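**Retrosynthetic overview**
1. The C6 isovalerate and C10 acetate go on last; the 8α,9α-epoxide comes from hydroxyl-directed epoxidation of a cyclohept-8-en-10-ol.
2. The seven-membered ring is closed last by ring-closing metathesis (C8=C9) between a C10 vinyl carbinol and a C6 methallyl carbinol on the cyclopentane.
3. Key C5–C6 bond: intermolecular boron aldol of a 4,4-disubstituted cyclopent-2-enone (α'-enolate) with 3-methylbut-3-enal; C4 then by isopropyl addition.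
4. The five-membered ring is formed first, by aldol condensation of a 1,4-keto aldehyde.
5. C10 and the quaternary C1 come from diethyl (S)-malate by two Fráter–Seebach alkylations (methallyl, then methyl).

Convention: C1–C10 are the daucane positions of the target (C1 quaternary CH3-bearing fusion carbon, C4 isopropyl carbinol, C5 fusion CH, C6 ester carbinol, C8/C9 epoxide, C10 acetoxy carbon); metal alkoxides that are only protonated on work-up are not numbered.

**Step 1**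
Reactants: 1 diethyl (S)-malate; 2 3-bromo-2-methylprop-1-ene
Product: 4 diethyl (2S,3R)-2-hydroxy-3-(2-methylprop-2-en-1-yl)butanedioate, via dilithium alkoxide enolate 3 (not isolated)
Conditions: LiN(i-Pr)2 (2.2 equiv), THF, −78 → −20 °C; then 2, −78 → −5 °C
Reagents that add atoms: none
Why: Fráter–Seebach alkylation: the chelated alkoxide–enolate is alkylated on the face away from the ester group on the carbinol carbon, setting the new centre anti (3R).

**Step 2**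
Reactants: 4 methallyl malate
Product: 6 diethyl (2S,3S)-2-hydroxy-3-methyl-3-(2-methylprop-2-en-1-yl)butanedioate, via dilithium alkoxide enolate 5 (not isolated)
Conditions: LiN(i-Pr)2 (2.3 equiv), THF, −78 → −10 °C; then MeI, DMPU, −78 → 0 °C
Reagents that add atoms: iodomethane, CI
Why: Second Fráter–Seebach alkylation: MeI again enters anti to the carbinol ester group, so the order methallyl-then-methyl fixes the quaternary centre (future C1) as 3S.

**Step 3**
Reactants: 6 quaternary malate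
Product: 7 (2S,3R)-3-(hydroxymethyl)-3,5-dimethylhex-5-ene-1,2-diol
Conditions: LiAlH4, THF, 0 °C → reflux; Fieser work-up
Reagents that add atoms: none
Why: Hydride reduction of both esters to primary alcohols; neither stereocentre is touched.

**Step 4**
Reactants: 7 triol
Product: 8 (2R)-2-[(4S)-2,2-dimethyl-1,3-dioxolan-4-yl]-2,4-dimethylpent-4-en-1-ol
Conditions: Me2C(OMe)2, PPTS (cat.), acetone, rt
Reagents that add atoms: 2,2-dimethoxypropane, COC(C)(C)OC
Why: Thermodynamic acetonide formation takes the terminal 1,2-diol (dioxolane preferred over the 1,3-dioxane), leaving the neopentyl CH2OH free.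

**Step 5**
Reactants: 8 acetonide alcohol
Product: 9 (2S)-2-[(4S)-2,2-dimethyl-1,3-dioxolan-4-yl]-2,4-dimethylpent-4-enal
Conditions: Dess–Martin periodinane, CH2Cl2, 0 °C → rt
Reagents that add atoms: none
Why: Dess–Martin oxidation of the primary alcohol; the aldehyde has a quaternary α-carbon and cannot epimerise.

**Step 6**
Reactants: 9 enal
Product: 11 (2S)-2-[(4S)-2,2-dimethyl-1,3-dioxolan-4-yl]-2-methyl-4-oxopentanal, via ozonide 10 (not isolated)
Conditions: O3, CH2Cl2, −78 °C; then PPh3, −78 °C → rt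
Reagents that add atoms: ozone, [O-][O+]=O
Why: Ozonolysis with reductive work-up turns the only alkene (1,1-disubstituted) into the methyl ketone.

**Step 7**
Reactants: 11 keto aldehyde
Product: 13 (4R)-4-[(4S)-2,2-dimethyl-1,3-dioxolan-4-yl]-4-methylcyclopent-2-en-1-one, via aldol adduct 12 (not isolated)
Conditions: KOH (0.2 equiv), EtOH, 0 °C → rt
Reagents that add atoms: none
Why: Intramolecular aldol condensation: the methyl ketone enolate can only close onto the non-enolisable aldehyde, and dehydration gives the cyclopentenone.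

**Step 8**
Reactants: 14 3-methylbut-3-en-1-ol
Product: 15 3-methylbut-3-enal
Conditions: Dess–Martin periodinane, CH2Cl2, 0 °C; cold aq. NaHCO3/Na2S2O3 wash, dried solution used at once
Reagents that add atoms: none
Why: Dess–Martin oxidation under non-basic conditions keeps the alkene out of conjugation.

**Step 9** (key step)
Reactants: 13 cyclopentenone; 15 3-methylbut-3-enal
Product: 17 (4S,5S)-4-[(4S)-2,2-dimethyl-1,3-dioxolan-4-yl]-5-[(1S)-1-hydroxy-3-methylbut-3-en-1-yl]-4-methylcyclopent-2-en-1-one, via dicyclohexylboron dienolate 16 (not isolated)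
Conditions: (c-C6H11)2BCl, Et3N, Et2O, −78 → 0 °C; then 15 (1.5 equiv), −78 → −20 °C; then pH 7 buffer, MeOH, H2O2, 0 °C
Reagents that add atoms: none
Why: Intermolecular boron aldol: the ring-fixed (E)-enolate at the only enolisable carbon (C5) reacts through a Zimmerman–Traxler chair to give the anti aldol (C6 S), and the aldehyde approaches anti to the bulky dioxolanyl group on C1 (C5 S).

**Step 10**
Reactants: 17 aldol
Product: 18 (4S,5S)-5-[(1S)-1-{[tert-butyl(dimethyl)silyl]oxy}-3-methylbut-3-en-1-yl]-4-[(4S)-2,2-dimethyl-1,3-dioxolan-4-yl]-4-methylcyclopent-2-en-1-one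
Conditions: TBSOTf, 2,6-lutidine, CH2Cl2, −78 °C
Reagents that add atoms: tert-butyldimethylsilyl trifluoromethanesulfonate, CC(C)(C)[Si](C)(C)OS(=O)(=O)C(F)(F)F
Why: Silylation of the β-hydroxy ketone under non-nucleophilic base blocks retro-aldol in the later organometallic step.

**Step 11**
Reactants: 18 silyl ether enone
Product: 19 (2S,3S)-2-[(1S)-1-{[tert-butyl(dimethyl)silyl]oxy}-3-methylbut-3-en-1-yl]-3-[(4S)-2,2-dimethyl-1,3-dioxolan-4-yl]-3-methylcyclopentan-1-one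
Conditions: [(Ph3P)CuH]6 (0.4 equiv), toluene, H2O (5 equiv), rt
Reagents that add atoms: none
Why: Copper hydride conjugate reduction is selective for the enone C=C and leaves the isolated 1,1-disubstituted alkene alone.

**Step 12**
Reactants: 19 cyclopentanone
Product: 20 (1R,2S,3S)-2-[(1S)-1-{[tert-butyl(dimethyl)silyl]oxy}-3-methylbut-3-en-1-yl]-3-[(4S)-2,2-dimethyl-1,3-dioxolan-4-yl]-3-methyl-1-(propan-2-yl)cyclopentan-1-ol
Conditions: i-PrMgCl, CeCl3 (anhydrous), THF, −78 → 0 °C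
Reagents that add atoms: isopropylmagnesium chloride, CC(C)[Mg]Cl
Why: Organocerium 1,2-addition (low basicity limits enolisation and β-hydride reduction) occurs anti to the C5 side chain, giving C4 (R) with OH cis to that chain.

**Step 13**
Reactants: 20 acetonide
Product: 21 (1S)-1-[(1S,2S,3R)-2-[(1S)-1-{[tert-butyl(dimethyl)silyl]oxy}-3-methylbut-3-en-1-yl]-3-hydroxy-1-methyl-3-(propan-2-yl)cyclopentyl]ethane-1,2-diol
Conditions: PPTS, MeOH, 40 °C
Reagents that add atoms: none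
Why: Acid-catalysed transketalisation frees the terminal 1,2-diol while the hindered secondary silyl ether and the tertiary alcohol survive.

**Step 14**
Reactants: 21 diol
Product: 22 (2S)-2-[(1S,2S,3R)-2-[(1S)-1-{[tert-butyl(dimethyl)silyl]oxy}-3-methylbut-3-en-1-yl]-3-hydroxy-1-methyl-3-(propan-2-yl)cyclopentyl]-2-hydroxyethyl 4-methylbenzenesulfonate
Conditions: TsCl, Et3N, Bu2SnO (cat.), CH2Cl2, rt
Reagents that add atoms: 4-methylbenzenesulfonyl chloride, Cc1ccc(cc1)S(=O)(=O)Cl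
Why: Stannylene-acetal-mediated sulfonylation tosylates only the primary oxygen of the 1,2-diol.

**Step 15**
Reactants: 22 tosylate
Product: 23 (1R,2S,3S)-2-[(1S)-1-{[tert-butyl(dimethyl)silyl]oxy}-3-methylbut-3-en-1-yl]-3-methyl-3-[(2S)-oxiran-2-yl]-1-(propan-2-yl)cyclopentan-1-ol
Conditions: K2CO3, MeOH, 0 °C → rt
Reagents that add atoms: none
Why: Intramolecular Williamson epoxide closure: the C10 alkoxide displaces the primary tosylate, so C10 keeps its configuration.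

**Step 16**
Reactants: 23 epoxide
Product: 24 (1R)-1-[(1S,2S,3R)-2-[(1S)-1-{[tert-butyl(dimethyl)silyl]oxy}-3-methylbut-3-en-1-yl]-3-hydroxy-1-methyl-3-(propan-2-yl)cyclopentyl]prop-2-en-1-ol
Conditions: Me3S+ I− (4 equiv), n-BuLi (3.8 equiv), THF, −10 °C → rt
Reagents that add atoms: trimethylsulfonium iodide, C[S+](C)C.[I-]
Why: Sulfonium-ylide epoxide homologation: the ylide opens the epoxide at the terminal CH2 and base-induced loss of Me2S gives the allylic alcohol with C10 untouched (descriptor changes to R by priority only).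

**Step 17**
Reactants: 24 diene
Product: 25 (1S,4R,5S,6S,10R)-6-{[tert-butyl(dimethyl)silyl]oxy}dauc-8-ene-4,10-diol (trans-fused bicyclo[5.3.0]dec-8-ene; 4β-OH, 6α-OSi, 10α-OH)
Conditions: second-generation Hoveyda–Grubbs catalyst (5 mol %), toluene (2 mM), 80 °C
Reagents that add atoms: none
Why: Ring-closing metathesis between the vinyl group and the methallyl alkene closes the trans-fused seven-membered ring as the trisubstituted C8=C9 alkene with loss of ethene.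

**Step 18**
Reactants: 25 cycloheptenol
Product: 26 (1S,4R,5S,6S,8R,9S,10S)-6-{[tert-butyl(dimethyl)silyl]oxy}-8,9-epoxydaucane-4,10-diol (8α,9α-epoxide)
Conditions: VO(acac)2 (5 mol %), t-BuOOH, CH2Cl2, 0 °C → rt
Reagents that add atoms: tert-butyl hydroperoxide, CC(C)(C)OO
Why: Vanadium-catalysed hydroxyl-directed epoxidation delivers oxygen syn to the allylic C10 hydroxyl, setting C8 (R) and C9 (S).

**Step 19**
Reactants: 26 epoxy diol
Product: 27 (1S,4R,5S,6S,8R,9S,10S)-6-{[tert-butyl(dimethyl)silyl]oxy}-8,9-epoxy-4-hydroxydaucan-10-yl acetate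
Conditions: Ac2O, pyridine, DMAP (cat.), CH2Cl2, rt
Reagents that add atoms: acetic anhydride, CC(=O)OC(C)=O
Why: DMAP-catalysed acylation of the only free secondary hydroxyl; the tertiary C4 hydroxyl is too hindered to react.

**Step 20**
Reactants: 27 acetate
Product: 28 (1S,4R,5S,6S,8R,9S,10S)-8,9-epoxy-4,6-dihydroxydaucan-10-yl acetate
Conditions: HF·pyridine, pyridine, THF, 0 °C → rt
Reagents that add atoms: none
Why: Buffered fluoride desilylation frees the C6 hydroxyl without opening the trisubstituted epoxide or cleaving the acetate.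

**Step 21**
Reactants: 28 C6 alcohol
Product: 29 (1S,4R,5S,6S,8R,9S,10S)-10-acetoxy-8,9-epoxy-4-hydroxydaucan-6-yl 3-methylbutanoate (target)
Conditions: 3-methylbutanoyl chloride, pyridine, DMAP, CH2Cl2, 0 °C → rt
Reagents that add atoms: 3-methylbutanoyl chloride, CC(C)CC(=O)Cl
Why: DMAP-catalysed esterification of the C6 secondary alcohol; the tertiary C4 hydroxyl stays free.

**Compound list**
1 | diethyl (2S)-2-hydroxybutanedioate (diethyl L-malate) | CCOC(=O)C[C@H](O)C(=O)OCC | starting material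
2 | 3-bromo-2-methylprop-1-ene | C=C(C)CBr | starting material
3 | dilithium alkoxide enolate of 1 | CCOC(=O)[C@@H]([O-])C=C([O-])OCC.[Li+].[Li+] | intermediate
4 | diethyl (2S,3R)-2-hydroxy-3-(2-methylprop-2-en-1-yl)butanedioate | CCOC(=O)[C@@H](O)[C@@H](CC(C)=C)C(=O)OCC | intermediate
5 | dilithium alkoxide enolate of 4 | CCOC(=O)[C@@H]([O-])C(CC(C)=C)=C([O-])OCC.[Li+].[Li+] | intermediate
6 | diethyl (2S,3S)-2-hydroxy-3-methyl-3-(2-methylprop-2-en-1-yl)butanedioate | C=C(C)C[C@]([C@H](O)C(=O)OCC)(C)C(=O)OCC | intermediate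
7 | (2S,3R)-3-(hydroxymethyl)-3,5-dimethylhex-5-ene-1,2-diol | C=C(C)C[C@]([C@H](O)CO)(C)CO | intermediate
8 | (2R)-2-[(4S)-2,2-dimethyl-1,3-dioxolan-4-yl]-2,4-dimethylpent-4-en-1-ol | C=C(C)C[C@]([C@H]1COC(C)(C)O1)(C)CO | intermediate
9 | (2S)-2-[(4S)-2,2-dimethyl-1,3-dioxolan-4-yl]-2,4-dimethylpent-4-enal | C=C(C)C[C@]([C@H]1COC(C)(C)O1)(C)C=O | intermediate
10 | ozonide of 9: (2S)-2-[(4S)-2,2-dimethyl-1,3-dioxolan-4-yl]-2-methyl-3-(3-methyl-1,2,4-trioxolan-3-yl)propanal (trioxolane epimers) | CC1(C[C@]([C@H]2COC(C)(C)O2)(C)C=O)OCOO1 | intermediate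
11 | (2S)-2-[(4S)-2,2-dimethyl-1,3-dioxolan-4-yl]-2-methyl-4-oxopentanal | CC(=O)C[C@]([C@H]1COC(C)(C)O1)(C)C=O | intermediate
12 | (4R)-4-[(4S)-2,2-dimethyl-1,3-dioxolan-4-yl]-3-hydroxy-4-methylcyclopentan-1-one (C3 epimers) | O=C1C[C@]([C@H]2COC(C)(C)O2)(C)C(O)C1 | intermediate
13 | (4R)-4-[(4S)-2,2-dimethyl-1,3-dioxolan-4-yl]-4-methylcyclopent-2-en-1-one | O=C1C[C@]([C@H]2COC(C)(C)O2)(C)C=C1 | intermediate
14 | 3-methylbut-3-en-1-ol | C=C(C)CCO | starting material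
15 | 3-methylbut-3-enal | C=C(C)CC=O | intermediate
16 | dicyclohexylboron dienolate of 13 (O-bound at C4; C4=C5 and C2=C3; stereocentres as in 13) | B(C1CCCCC1)(C2CCCCC2)OC3=C[C@]([C@H]4COC(C)(C)O4)(C)C=C3 | intermediate
17 | (4S,5S)-4-[(4S)-2,2-dimethyl-1,3-dioxolan-4-yl]-5-[(1S)-1-hydroxy-3-methylbut-3-en-1-yl]-4-methylcyclopent-2-en-1-one | C=C(C)C[C@H](O)[C@H]1C(=O)C=C[C@]1(C)[C@H]2COC(C)(C)O2 | intermediate
18 | (4S,5S)-5-[(1S)-1-{[tert-butyl(dimethyl)silyl]oxy}-3-methylbut-3-en-1-yl]-4-[(4S)-2,2-dimethyl-1,3-dioxolan-4-yl]-4-methylcyclopent-2-en-1-one | C=C(C)C[C@H](O[Si](C)(C)C(C)(C)C)[C@H]1C(=O)C=C[C@]1(C)[C@H]2COC(C)(C)O2 | intermediate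
19 | (2S,3S)-2-[(1S)-1-{[tert-butyl(dimethyl)silyl]oxy}-3-methylbut-3-en-1-yl]-3-[(4S)-2,2-dimethyl-1,3-dioxolan-4-yl]-3-methylcyclopentan-1-one | C=C(C)C[C@H](O[Si](C)(C)C(C)(C)C)[C@H]1C(=O)CC[C@]1(C)[C@H]2COC(C)(C)O2 | intermediate
20 | (1R,2S,3S)-2-[(1S)-1-{[tert-butyl(dimethyl)silyl]oxy}-3-methylbut-3-en-1-yl]-3-[(4S)-2,2-dimethyl-1,3-dioxolan-4-yl]-3-methyl-1-(propan-2-yl)cyclopentan-1-ol | C=C(C)C[C@H](O[Si](C)(C)C(C)(C)C)[C@H]1[C@](O)(C(C)C)CC[C@]1(C)[C@H]2COC(C)(C)O2 | intermediate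
21 | (1S)-1-[(1S,2S,3R)-2-[(1S)-1-{[tert-butyl(dimethyl)silyl]oxy}-3-methylbut-3-en-1-yl]-3-hydroxy-1-methyl-3-(propan-2-yl)cyclopentyl]ethane-1,2-diol | C=C(C)C[C@H](O[Si](C)(C)C(C)(C)C)[C@H]1[C@](O)(C(C)C)CC[C@]1(C)[C@H](O)CO | intermediate
22 | (2S)-2-[(1S,2S,3R)-2-[(1S)-1-{[tert-butyl(dimethyl)silyl]oxy}-3-methylbut-3-en-1-yl]-3-hydroxy-1-methyl-3-(propan-2-yl)cyclopentyl]-2-hydroxyethyl 4-methylbenzenesulfonate | C=C(C)C[C@H](O[Si](C)(C)C(C)(C)C)[C@H]1[C@](O)(C(C)C)CC[C@]1(C)[C@H](O)COS(=O)(=O)c2ccc(C)cc2 | intermediate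
23 | (1R,2S,3S)-2-[(1S)-1-{[tert-butyl(dimethyl)silyl]oxy}-3-methylbut-3-en-1-yl]-3-methyl-3-[(2S)-oxiran-2-yl]-1-(propan-2-yl)cyclopentan-1-ol | C=C(C)C[C@H](O[Si](C)(C)C(C)(C)C)[C@H]1[C@](O)(C(C)C)CC[C@]1(C)[C@H]2CO2 | intermediate
24 | (1R)-1-[(1S,2S,3R)-2-[(1S)-1-{[tert-butyl(dimethyl)silyl]oxy}-3-methylbut-3-en-1-yl]-3-hydroxy-1-methyl-3-(propan-2-yl)cyclopentyl]prop-2-en-1-ol | C=C(C)C[C@H](O[Si](C)(C)C(C)(C)C)[C@H]1[C@](O)(C(C)C)CC[C@]1(C)[C@H](O)C=C | intermediate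
25 | (1S,4R,5S,6S,10R)-6-{[tert-butyl(dimethyl)silyl]oxy}dauc-8-ene-4,10-diol | O[C@@H]1C=C(C)C[C@H](O[Si](C)(C)C(C)(C)C)[C@@H]2[C@]1(C)CC[C@@]2(O)C(C)C | intermediate
26 | (1S,4R,5S,6S,8R,9S,10S)-6-{[tert-butyl(dimethyl)silyl]oxy}-8,9-epoxydaucane-4,10-diol | O[C@@H]1[C@@H]2O[C@]2(C)C[C@H](O[Si](C)(C)C(C)(C)C)[C@@H]2[C@]1(C)CC[C@@]2(O)C(C)C | intermediate
27 | (1S,4R,5S,6S,8R,9S,10S)-6-{[tert-butyl(dimethyl)silyl]oxy}-8,9-epoxy-4-hydroxydaucan-10-yl acetate | CC(=O)O[C@@H]1[C@@H]2O[C@]2(C)C[C@H](O[Si](C)(C)C(C)(C)C)[C@@H]2[C@]1(C)CC[C@@]2(O)C(C)C | intermediate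
28 | (1S,4R,5S,6S,8R,9S,10S)-8,9-epoxy-4,6-dihydroxydaucan-10-yl acetate | CC(=O)O[C@@H]1[C@@H]2O[C@]2(C)C[C@H](O)[C@@H]2[C@]1(C)CC[C@@]2(O)C(C)C | intermediate
29 | (1S,4R,5S,6S,8R,9S,10S)-10-acetoxy-8,9-epoxy-4-hydroxydaucan-6-yl 3-methylbutanoate | CC(=O)O[C@@H]1[C@@H]2O[C@]2(C)C[C@H](OC(=O)CC(C)C)[C@@H]2[C@]1(C)CC[C@@]2(O)C(C)C | target

**Totals**
Total steps: 21. Longest linear sequence: 20 steps (steps 1–7 and 9–21; step 8 is the side branch to aldehyde 15).

**Three steps most likely to fail, with fallbacks**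

Step 9 (key aldol). Aldehyde 15 isomerises easily to the conjugated enal, and both enolate-face and anti/syn selectivity must be good. The fallback makes the C6–C7 bond by carbonyl allylation instead; it sets out from 13 and comes back at 20. Enone 13 is deprotonated with LiN(i-Pr)2 and trapped with monomeric formaldehyde, anti to the dioxolanyl group, to give the hydroxymethyl enone F1. TBSCl/imidazole gives the silyl ether F2, and H2 over Pd/C gives the cyclopentanone F3. i-PrMgCl/CeCl3 adds anti to the C5 substituent to give the tertiary alcohol F4, and Bu4NF then gives the diol F5. Dess–Martin oxidation of the primary alcohol gives the β-hydroxy aldehyde F6. Chelation-controlled methallylation with CH2=C(CH3)CH2SnBu3 and MgBr2·OEt2 (CH2Cl2, −20 °C) gives the methallyl diol F7; the six-membered magnesium chelate between the aldehyde and the C4 hydroxyl exposes the face syn to H5, which gives C6 (S). Silylation of the secondary hydroxyl only (TBSOTf, 2,6-lutidine, −78 °C) returns to 20.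

Step 12 (isopropyl addition). A secondary Grignard on a hindered, enolisable ketone may enolise or reduce it. An isopropenyl nucleophile followed by hydrogenation is safer, but it cannot be used while the methallyl alkene is present. The fallback therefore runs on an alkene-free series; it sets out from 13 and comes back at 21. Commercial ethyl (2-methyl-1,3-dioxolan-2-yl)acetate is reduced with i-Bu2AlH at −78 °C to the ketal aldehyde F8. The boron aldol of 13 with F8 under the step 9 conditions gives the ketal aldol F9, and TBSOTf/2,6-lutidine gives the silyl ether F10. CH2=C(CH3)MgBr/CeCl3 adds 1,2 to the enone, anti to the C5 side chain, to give the dienol F11. Hydroxyl-directed hydrogenation (H2, [Ir(cod)(PCy3)(py)]PF6, CH2Cl2) saturates the ring alkene and the isopropenyl group to give the isopropyl carbinol F12. PPTS in wet acetone removes the ketone ketal and the acetonide together to give the keto diol F13. Wittig methylenation with excess Ph3P=CH2 returns to 21.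

Step 16 (ylide homologation). The epoxide sits next to a quaternary centre and the substrate carries a free tertiary alkoxide under strongly basic conditions. The fallback replaces steps 14–16; it sets out from 21 and comes back at 24. NaIO4 (THF/H2O) cleaves the diol to the neopentyl aldehyde F14. CH2=CHMgBr gives the allylic alcohol F15 as C10 epimers, the Felkin product being the unwanted one. Dess–Martin oxidation gives the vinyl ketone F16. Reduction with (S)-2-methyl-CBS-oxazaborolidine and catecholborane (toluene, −78 °C), which should work in the same sense as the Felkin preference, returns to 24.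

**Further compounds**
F1 | step 9 | (4S,5S)-4-[(4S)-2,2-dimethyl-1,3-dioxolan-4-yl]-5-(hydroxymethyl)-4-methylcyclopent-2-en-1-one | OC[C@H]1C(=O)C=C[C@]1(C)[C@H]2COC(C)(C)O2
F2 | step 9 | (4S,5S)-5-({[tert-butyl(dimethyl)silyl]oxy}methyl)-4-[(4S)-2,2-dimethyl-1,3-dioxolan-4-yl]-4-methylcyclopent-2-en-1-one | CC(C)(C)[Si](C)(C)OC[C@H]1C(=O)C=C[C@]1(C)[C@H]2COC(C)(C)O2
F3 | step 9 | (2S,3S)-2-({[tert-butyl(dimethyl)silyl]oxy}methyl)-3-[(4S)-2,2-dimethyl-1,3-dioxolan-4-yl]-3-methylcyclopentan-1-one | CC(C)(C)[Si](C)(C)OC[C@H]1C(=O)CC[C@]1(C)[C@H]2COC(C)(C)O2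
F4 | step 9 | (1R,2S,3S)-2-({[tert-butyl(dimethyl)silyl]oxy}methyl)-3-[(4S)-2,2-dimethyl-1,3-dioxolan-4-yl]-3-methyl-1-(propan-2-yl)cyclopentan-1-ol | CC(C)(C)[Si](C)(C)OC[C@H]1[C@](O)(C(C)C)CC[C@]1(C)[C@H]2COC(C)(C)O2
F5 | step 9 | (1R,2S,3S)-3-[(4S)-2,2-dimethyl-1,3-dioxolan-4-yl]-2-(hydroxymethyl)-3-methyl-1-(propan-2-yl)cyclopentan-1-ol | OC[C@H]1[C@](O)(C(C)C)CC[C@]1(C)[C@H]2COC(C)(C)O2
F6 | step 9 | (1R,2S,5R)-2-[(4S)-2,2-dimethyl-1,3-dioxolan-4-yl]-5-hydroxy-2-methyl-5-(propan-2-yl)cyclopentane-1-carbaldehyde | O=C[C@H]1[C@](O)(C(C)C)CC[C@]1(C)[C@H]2COC(C)(C)O2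
F7 | step 9 | (1R,2S,3S)-3-[(4S)-2,2-dimethyl-1,3-dioxolan-4-yl]-2-[(1S)-1-hydroxy-3-methylbut-3-en-1-yl]-3-methyl-1-(propan-2-yl)cyclopentan-1-ol | C=C(C)C[C@H](O)[C@H]1[C@](O)(C(C)C)CC[C@]1(C)[C@H]2COC(C)(C)O2
F8 | step 12 | (2-methyl-1,3-dioxolan-2-yl)acetaldehyde | CC1(CC=O)OCCO1
F9 | step 12 | (4S,5S)-4-[(4S)-2,2-dimethyl-1,3-dioxolan-4-yl]-5-[(1S)-1-hydroxy-2-(2-methyl-1,3-dioxolan-2-yl)ethyl]-4-methylcyclopent-2-en-1-one | CC1(C[C@H](O)[C@H]2C(=O)C=C[C@]2(C)[C@H]3COC(C)(C)O3)OCCO1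
F10 | step 12 | (4S,5S)-5-[(1S)-1-{[tert-butyl(dimethyl)silyl]oxy}-2-(2-methyl-1,3-dioxolan-2-yl)ethyl]-4-[(4S)-2,2-dimethyl-1,3-dioxolan-4-yl]-4-methylcyclopent-2-en-1-one | CC1(C[C@H](O[Si](C)(C)C(C)(C)C)[C@H]2C(=O)C=C[C@]2(C)[C@H]3COC(C)(C)O3)OCCO1
F11 | step 12 | (1S,4S,5S)-5-[(1S)-1-{[tert-butyl(dimethyl)silyl]oxy}-2-(2-methyl-1,3-dioxolan-2-yl)ethyl]-4-[(4S)-2,2-dimethyl-1,3-dioxolan-4-yl]-4-methyl-1-(prop-1-en-2-yl)cyclopent-2-en-1-ol | CC1(C[C@H](O[Si](C)(C)C(C)(C)C)[C@H]2[C@](O)(C(C)=C)C=C[C@]2(C)[C@H]3COC(C)(C)O3)OCCO1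
F12 | step 12 | (1R,2S,3S)-2-[(1S)-1-{[tert-butyl(dimethyl)silyl]oxy}-2-(2-methyl-1,3-dioxolan-2-yl)ethyl]-3-[(4S)-2,2-dimethyl-1,3-dioxolan-4-yl]-3-methyl-1-(propan-2-yl)cyclopentan-1-ol | CC1(C[C@H](O[Si](C)(C)C(C)(C)C)[C@H]2[C@](O)(C(C)C)CC[C@]2(C)[C@H]3COC(C)(C)O3)OCCO1
F13 | step 12 | (4S)-4-{[tert-butyl(dimethyl)silyl]oxy}-4-[(1S,2S,5R)-2-[(1S)-1,2-dihydroxyethyl]-5-hydroxy-2-methyl-5-(propan-2-yl)cyclopentyl]butan-2-one | CC(=O)C[C@H](O[Si](C)(C)C(C)(C)C)[C@H]1[C@](O)(C(C)C)CC[C@]1(C)[C@H](O)CO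
F14 | step 16 | (1S,2S,3R)-2-[(1S)-1-{[tert-butyl(dimethyl)silyl]oxy}-3-methylbut-3-en-1-yl]-3-hydroxy-1-methyl-3-(propan-2-yl)cyclopentane-1-carbaldehyde | C=C(C)C[C@H](O[Si](C)(C)C(C)(C)C)[C@H]1[C@](O)(C(C)C)CC[C@]1(C)C=O
F15 | step 16 | 1-[(1S,2S,3R)-2-[(1S)-1-{[tert-butyl(dimethyl)silyl]oxy}-3-methylbut-3-en-1-yl]-3-hydroxy-1-methyl-3-(propan-2-yl)cyclopentyl]prop-2-en-1-ol (carbinol epimers) | C=C(C)C[C@H](O[Si](C)(C)C(C)(C)C)[C@H]1[C@](O)(C(C)C)CC[C@]1(C)C(O)C=C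
F16 | step 16 | 1-[(1S,2S,3R)-2-[(1S)-1-{[tert-butyl(dimethyl)silyl]oxy}-3-methylbut-3-en-1-yl]-3-hydroxy-1-methyl-3-(propan-2-yl)cyclopentyl]prop-2-en-1-one | C=C(C)C[C@H](O[Si](C)(C)C(C)(C)C)[C@H]1[C@](O)(C(C)C)CC[C@]1(C)C(=O)C=C
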